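**Plan**
1. Retrosynthesis: the four O–benzyl bonds are cut first, then the C3–O bond (hydroxylation of a flavanone enol ether) and the C2–H/C3–H bonds (reduction of a flavone).
2. Ring C of the flavone is cut at C4a–C4, C4–C3 and O1–C2. C4 is a carbonyl carbon between C4a of ring A and C3, and O1 sits on C8a next to C4a, so ring C maps onto an ortho-iodophenol, carbon monoxide and the arylacetylene that carries ring B.
3. The iodophenol is cut at C–I, at the benzylic C–H bond (hydrogenation of a 1,1-diarylethene) and at the aryl–C bond back to phloroacetophenone. Its only free hydroxyl (the future O1) is para to the C6 side chain, so the two carbons ortho to it are equivalent.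
4. Forward: ring A is bought; the side chain is attached (Grignard addition, dehydration) and hydrogenated; the para oxygen is freed and the ring iodinated; ring C closes in one three-component step that also brings in ring B; reduction, C3 hydroxylation and debenzylation finish the route.
5. Stereochemistry: the benzylic (R) centre comes from iridium-catalysed asymmetric hydrogenation, C2 from ruthenium–NHC-catalysed asymmetric hydrogenation of the flavone (both catalyst control), and C3 from the C2 aryl group, which sends the oxidant to the opposite face (2,3-trans).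

Key step: step 8

Assumption: the ligand antipodes named in steps 5 and 9 are those expected to give the configurations drawn; if a model substrate shows the opposite sense of induction, the mirror-image ligand is used.

**Route**

Step 1
Reactants: 1 2',4',6'-trihydroxyacetophenone (phloroacetophenone)
Product: 2 mono-MOM ether 1-[2,6-dihydroxy-4-(methoxymethoxy)phenyl]ethanone
Conditions: MOMCl (1.0 equiv), K2CO3, acetone, 0 °C to rt
Reagents that add atoms: chloromethyl methyl ether, COCCl
Why: Williamson etherification; the para hydroxyl is the most acidic and is not chelated to the acetyl group, so one equivalent of MOMCl should alkylate it selectively.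

Step 2
Reactants: 2 mono-MOM ether
Product: 3 ketone 1-[2,6-bis(benzyloxy)-4-(methoxymethoxy)phenyl]ethanone
Conditions: BnBr (2.5 equiv), K2CO3, DMF, 70 °C
Reagents that add atoms: benzyl bromide, BrCc1ccccc1
Why: Williamson etherification under forcing conditions that overcome the hydrogen bonding of the two ortho hydroxyls, while the MOM ether is inert to base.

Step 3
Reactants: 3 ketone; 4 1-(benzyloxy)-4-bromobenzene
Product: 6 tertiary carbinol 1-[2,6-bis(benzyloxy)-4-(methoxymethoxy)phenyl]-1-[4-(benzyloxy)phenyl]ethanol (racemic), via aryl Grignard reagent 5 (not isolated)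
Conditions: 4, Mg, THF, reflux; then 3, LaCl3·2LiCl, THF, 0 °C to rt; aq. NH4Cl
Reagents that add atoms: none
Why: Grignard addition to a ketone, in which LaCl3·2LiCl activates the hindered, doubly ortho-substituted carbonyl group for 1,2-addition over enolisation; the new carbinol centre is racemic and is removed in step 4.

Step 4
Reactants: 6 tertiary carbinol
Product: 7 diarylethene 1,3-bis(benzyloxy)-2-{1-[4-(benzyloxy)phenyl]ethenyl}-5-(methoxymethoxy)benzene
Conditions: PPTS (cat.), toluene, 4 Å MS, 50 °C
Reagents that add atoms: none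
Why: E1 dehydration of a tertiary, doubly benzylic alcohol whose only β-hydrogens are on the methyl group, so a single alkene can form, and the weak acid should leave the aryl MOM ether intact.

Step 5
Reactants: 7 diarylethene
Product: 8 diarylethane 1,3-bis(benzyloxy)-2-{(1R)-1-[4-(benzyloxy)phenyl]ethyl}-5-(methoxymethoxy)benzene
Conditions: [Ir(cod)((S)-t-Bu-PHOX)]BArF (1 mol%), H2 (1 bar), CH2Cl2, rt
Reagents that add atoms: none
Why: Iridium–N,P-catalysed asymmetric hydrogenation of a 1,1-diarylethene; the 2,6-bis(benzyloxy)aryl ring is twisted out of the alkene plane while the para-substituted ring stays conjugated, so the chiral catalyst sees a large and a small aryl group and should deliver hydrogen to the face that gives the (R) centre, and benzyl and MOM ethers are inert to the homogeneous catalyst.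

Step 6
Reactants: 8 diarylethane
Product: 9 phenol 3,5-bis(benzyloxy)-4-{(1R)-1-[4-(benzyloxy)phenyl]ethyl}phenol
Conditions: HCl (0.5 M), MeOH–THF, 40 °C
Reagents that add atoms: none
Why: Acid-catalysed transacetalisation of the aryl MOM ether to methanol; benzyl ethers are stable, and the acid is too dilute to protonate ring A at the carbon bearing the side chain, so the benzylic centre should be kept.

Step 7
Reactants: 9 phenol
Product: 10 iodophenol 3,5-bis(benzyloxy)-4-{(1R)-1-[4-(benzyloxy)phenyl]ethyl}-2-iodophenol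
Conditions: NIS (1.0 equiv), CH2Cl2, −20 to 0 °C, dark
Reagents that add atoms: N-iodosuccinimide, O=C1CCC(=O)N1I
Why: Electrophilic aromatic iodination ortho to the free phenol; the para position is blocked and the two ortho positions are equivalent, so only one mono-iodide can form, and one equivalent at low temperature limits di-iodination and spares the less activated 4-benzyloxyphenyl ring.

Step 8
Reactants: 10 iodophenol; 11 carbon monoxide; 12 1-(benzyloxy)-4-ethynylbenzene
Product: 15 protected flavone 5,7-bis(benzyloxy)-2-[4-(benzyloxy)phenyl]-6-{(1R)-1-[4-(benzyloxy)phenyl]ethyl}-4H-chromen-4-one, via ortho-hydroxyaryl ynone 13 (not isolated), via enaminone 14 (not isolated)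
Conditions: PdCl2(dppf) (5 mol%), CO (20 bar), 12 (1.5 equiv), Et2NH, 120 °C
Reagents that add atoms: none
Why: Oxidative addition of the C–I bond of 10 to zerovalent palladium (generated from PdCl2(dppf) by the amine and the alkyne) is followed by migratory insertion of carbon monoxide, and the resulting aroylpalladium iodide, a divalent palladium species, takes up the acetylide formed from 12 and diethylamine and releases ynone 13 by reductive elimination, which makes C4a–C4 and C4–C3. Diethylamine then adds to the triple bond to give enaminone 14, and the ortho phenol oxygen attacks C2 with loss of the amine, which makes O1–C2. The closest known reaction is the palladium-catalysed carbonylative Sonogashira coupling of 2-iodophenols with terminal arylacetylenes in diethylamine, with cyclisation to the flavone in the same pot. Ring C closes in the 6-endo mode at C2 by addition–elimination on the enaminone, and the amine adduct closes off the 5-exo path to the aurone. No stereocentre is formed, and the benzylic (R) centre has no C–H acidic enough for the amine, so it should pass through unchanged. The step requires carbon monoxide insertion to be faster than direct alkyne coupling (which would end in a 2-arylbenzofuran) and faster than capture of the aroyl complex by the amine, which the carbon monoxide pressure and the electron-rich aryl–palladium bond should secure; the ring fusion is fixed by the substrate, whose only free hydroxyl is para to the side chain with the iodine on one of its two equivalent neighbours.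

Step 9
Reactants: 15 protected flavone
Product: 16 flavanol (2S,4S)-5,7-bis(benzyloxy)-2-[4-(benzyloxy)phenyl]-6-{(1R)-1-[4-(benzyloxy)phenyl]ethyl}chroman-4-ol
Conditions: Ru(cod)(2-methylallyl)2 (5 mol%), (R,R)-SINpEt·HBF4 (10 mol%), KOt-Bu (15 mol%), H2 (100 bar), toluene, 40 °C
Reagents that add atoms: none
Why: Ruthenium–NHC-catalysed asymmetric hydrogenation of a flavone, known for this substrate class; the chiral carbene ligands (from 1,3-bis[(R)-1-(naphthalen-1-yl)ethyl]-4,5-dihydroimidazolium tetrafluoroborate) select the face of C2 for hydrogen delivery (2S), the C4 carbonyl is reduced as well, expected mainly to the 2,4-cis alcohol (a centre that step 10 removes, so a C4 epimer would converge), and benzenoid rings and benzyl ethers are not touched.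

Step 10
Reactants: 16 flavanol
Product: 17 flavanone (2S)-5,7-bis(benzyloxy)-2-[4-(benzyloxy)phenyl]-6-{(1R)-1-[4-(benzyloxy)phenyl]ethyl}chroman-4-one
Conditions: Dess–Martin periodinane, CH2Cl2, 0 °C to rt
Reagents that add atoms: none
Why: Dess–Martin oxidation of the benzylic secondary alcohol to the ketone under non-basic conditions, so ring C cannot open by retro-oxa-Michael reaction and C2 should keep its configuration.

Step 11
Reactants: 17 flavanone
Product: 20 protected dihydroflavonol (2R,3R)-5,7-bis(benzyloxy)-2-[4-(benzyloxy)phenyl]-6-{(1R)-1-[4-(benzyloxy)phenyl]ethyl}-3-hydroxychroman-4-one, via trimethylsilyl enol ether 18 (not isolated), via silyloxy epoxide 19 (not isolated)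
Conditions: TMSOTf, Et3N, CH2Cl2, 0 °C; then DMDO, acetone, −40 to 0 °C; then aq. citric acid, THF, 0 °C
Reagents that add atoms: dimethyldioxirane, CC1(C)OO1
Why: Rubottom oxidation; soft enolisation gives the silyl enol ether without a free enolate that could open ring C, dimethyldioxirane epoxidises it on the face opposite to the C2 aryl group, and mild acid opens the silyloxy epoxide to the 3-hydroxy ketone with the hydroxyl trans to the aryl group, which sets C3 as (R).

Step 12
Reactants: 20 protected dihydroflavonol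
Product: 21 (2R,3R)-3,5,7-trihydroxy-2-(4-hydroxyphenyl)-6-[(1R)-1-(4-hydroxyphenyl)ethyl]chroman-4-one (target)
Conditions: H2 (1 atm), 10% Pd/C, EtOAc–MeOH, rt
Reagents that add atoms: none
Why: Hydrogenolysis of the four benzyl aryl ethers over palladium on carbon under neutral conditions at atmospheric pressure, which should spare the hydrogen-bonded C4 ketone, the C2–O1 bond and the diarylmethine, and avoids the base that would epimerise C2 and C3.

**Compound list**
1 | 2',4',6'-trihydroxyacetophenone (phloroacetophenone) | CC(=O)c1c(O)cc(O)cc1O | starting material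
2 | 1-[2,6-dihydroxy-4-(methoxymethoxy)phenyl]ethanone | CC(=O)c1c(O)cc(OCOC)cc1O | intermediate
3 | 1-[2,6-bis(benzyloxy)-4-(methoxymethoxy)phenyl]ethanone | CC(=O)c1c(OCc2ccccc2)cc(OCOC)cc1OCc1ccccc1 | intermediate
4 | 1-(benzyloxy)-4-bromobenzene | Brc1ccc(OCc2ccccc2)cc1 | starting material
5 | [4-(benzyloxy)phenyl]magnesium bromide | Br[Mg]c1ccc(OCc2ccccc2)cc1 | intermediate
6 | 1-[2,6-bis(benzyloxy)-4-(methoxymethoxy)phenyl]-1-[4-(benzyloxy)phenyl]ethanol, racemic | CC(O)(c1ccc(OCc2ccccc2)cc1)c1c(OCc2ccccc2)cc(OCOC)cc1OCc1ccccc1 | intermediate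
7 | 1,3-bis(benzyloxy)-2-{1-[4-(benzyloxy)phenyl]ethenyl}-5-(methoxymethoxy)benzene | C=C(c1ccc(OCc2ccccc2)cc1)c1c(OCc2ccccc2)cc(OCOC)cc1OCc1ccccc1 | intermediate
8 | 1,3-bis(benzyloxy)-2-{(1R)-1-[4-(benzyloxy)phenyl]ethyl}-5-(methoxymethoxy)benzene | C[C@H](c1ccc(OCc2ccccc2)cc1)c1c(OCc2ccccc2)cc(OCOC)cc1OCc1ccccc1 | intermediate
9 | 3,5-bis(benzyloxy)-4-{(1R)-1-[4-(benzyloxy)phenyl]ethyl}phenol | C[C@H](c1ccc(OCc2ccccc2)cc1)c1c(OCc2ccccc2)cc(O)cc1OCc1ccccc1 | intermediate
10 | 3,5-bis(benzyloxy)-4-{(1R)-1-[4-(benzyloxy)phenyl]ethyl}-2-iodophenol | C[C@H](c1ccc(OCc2ccccc2)cc1)c1c(OCc2ccccc2)cc(O)c(I)c1OCc1ccccc1 | intermediate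
11 | carbon monoxide | [C-]#[O+] | starting material
12 | 1-(benzyloxy)-4-ethynylbenzene | C#Cc1ccc(OCc2ccccc2)cc1 | starting material
13 | 1-[2,4-bis(benzyloxy)-3-{(1R)-1-[4-(benzyloxy)phenyl]ethyl}-6-hydroxyphenyl]-3-[4-(benzyloxy)phenyl]prop-2-yn-1-one | C[C@H](c1ccc(OCc2ccccc2)cc1)c1c(OCc2ccccc2)cc(O)c(C(=O)C#Cc2ccc(OCc3ccccc3)cc2)c1OCc1ccccc1 | intermediate
14 | (2E)-1-[2,4-bis(benzyloxy)-3-{(1R)-1-[4-(benzyloxy)phenyl]ethyl}-6-hydroxyphenyl]-3-[4-(benzyloxy)phenyl]-3-(diethylamino)prop-2-en-1-one (E drawn; the geometry does not matter for the closure) | C[C@H](c1ccc(OCc2ccccc2)cc1)c1c(OCc2ccccc2)cc(O)c(C(=O)/C=C(/N(CC)CC)c2ccc(OCc3ccccc3)cc2)c1OCc1ccccc1 | intermediate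
15 | 5,7-bis(benzyloxy)-2-[4-(benzyloxy)phenyl]-6-{(1R)-1-[4-(benzyloxy)phenyl]ethyl}-4H-chromen-4-one | C[C@H](c1ccc(OCc2ccccc2)cc1)c1c(OCc2ccccc2)cc2c(c1OCc1ccccc1)C(=O)C=C(c1ccc(OCc3ccccc3)cc1)O2 | intermediate
16 | (2S,4S)-5,7-bis(benzyloxy)-2-[4-(benzyloxy)phenyl]-6-{(1R)-1-[4-(benzyloxy)phenyl]ethyl}chroman-4-ol (2,4-cis) | C[C@H](c1ccc(OCc2ccccc2)cc1)c1c(OCc2ccccc2)cc2c(c1OCc1ccccc1)[C@@H](O)C[C@@H](c1ccc(OCc3ccccc3)cc1)O2 | intermediate
17 | (2S)-5,7-bis(benzyloxy)-2-[4-(benzyloxy)phenyl]-6-{(1R)-1-[4-(benzyloxy)phenyl]ethyl}chroman-4-one | C[C@H](c1ccc(OCc2ccccc2)cc1)c1c(OCc2ccccc2)cc2c(c1OCc1ccccc1)C(=O)C[C@@H](c1ccc(OCc3ccccc3)cc1)O2 | intermediate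
18 | (2S)-5,7-bis(benzyloxy)-2-[4-(benzyloxy)phenyl]-6-{(1R)-1-[4-(benzyloxy)phenyl]ethyl}-4-(trimethylsilyloxy)-2H-chromene | C[C@H](c1ccc(OCc2ccccc2)cc1)c1c(OCc2ccccc2)cc2c(c1OCc1ccccc1)C(O[Si](C)(C)C)=C[C@@H](c1ccc(OCc3ccccc3)cc1)O2 | intermediate
19 | 3,4-epoxide of 18 with the oxirane oxygen anti to the C2 aryl group and the trimethylsilyloxy group on C4; (2R,3R,4R) in flavan numbering | C[C@H](c1ccc(OCc2ccccc2)cc1)c1c(OCc2ccccc2)cc2c(c1OCc1ccccc1)[C@]1(O[Si](C)(C)C)O[C@@H]1[C@@H](c1ccc(OCc3ccccc3)cc1)O2 | intermediate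
20 | (2R,3R)-5,7-bis(benzyloxy)-2-[4-(benzyloxy)phenyl]-6-{(1R)-1-[4-(benzyloxy)phenyl]ethyl}-3-hydroxychroman-4-one | C[C@H](c1ccc(OCc2ccccc2)cc1)c1c(OCc2ccccc2)cc2c(c1OCc1ccccc1)C(=O)[C@H](O)[C@@H](c1ccc(OCc3ccccc3)cc1)O2 | intermediate
21 | (2R,3R)-3,5,7-trihydroxy-2-(4-hydroxyphenyl)-6-[(1R)-1-(4-hydroxyphenyl)ethyl]chroman-4-one | C[C@H](c1ccc(O)cc1)c1c(O)cc2c(c1O)C(=O)[C@H](O)[C@@H](c1ccc(O)cc1)O2 | target

**Step count and risks**

Total step count: 12. Longest linear sequence: 12 steps (1 to 21).

Steps most likely to fail: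

1. Step 8. At the doubly ortho-substituted iodide, turnover may be slow enough that the alkyne couples before carbon monoxide has inserted, or that diethylamine captures the aroylpalladium as the amide. The fallback builds the same ynone without palladium. It sets out from phenol 9 and alkyne 12. Ortho-formylation of 9 (MgCl2, Et3N, paraformaldehyde, MeCN, reflux) should give the salicylaldehyde 2,4-bis(benzyloxy)-3-{(1R)-1-[4-(benzyloxy)phenyl]ethyl}-6-hydroxybenzaldehyde F1. Alkyne 12 is deprotonated (n-BuLi, THF, −78 °C) to lithium [4-(benzyloxy)phenyl]acetylide F2, and 2.2 equivalents are added to F1 to give the propargylic alcohol 1-[2,4-bis(benzyloxy)-3-{(1R)-1-[4-(benzyloxy)phenyl]ethyl}-6-hydroxyphenyl]-3-[4-(benzyloxy)phenyl]prop-2-yn-1-ol F3 as a mixture of carbinol epimers. Oxidation with MnO2 (CH2Cl2, rt) returns to the route at ynone 13, which in Et2NH–EtOH at rt should pass through enaminone 14 to flavone 15.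

2. Step 5. The catalyst may discriminate poorly between the two alkene faces, or the acidic iridium hydride may oligomerise the electron-rich alkene. The fallback replaces asymmetric induction by resolution. It sets out from alkene 7, which is hydrogenated without selectivity (RhCl(PPh3)3, H2 (5 bar), benzene–EtOH, 50 °C) to racemic 1,3-bis(benzyloxy)-2-{1-[4-(benzyloxy)phenyl]ethyl}-5-(methoxymethoxy)benzene F4. The MOM ether is removed as in step 6 to give racemic 3,5-bis(benzyloxy)-4-{1-[4-(benzyloxy)phenyl]ethyl}phenol F5. The enantiomers of F5 are separated by preparative chromatography on a chiral stationary phase (amylose tris(3,5-dimethylphenylcarbamate) type), and the (R) enantiomer is phenol 9, where the route is rejoined.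

3. Step 9. Hydrogen uptake may be slow at the hindered, electron-rich pyranone, or the facial selectivity at C2 may be poor. The fallback is a non-selective conjugate reduction followed by kinetic resolution. It sets out from flavone 15, which is reduced with LiBH(s-Bu)3 (THF, −78 °C) to the flavanone as a mixture of C2 epimers, 5,7-bis(benzyloxy)-2-[4-(benzyloxy)phenyl]-6-{(1R)-1-[4-(benzyloxy)phenyl]ethyl}chroman-4-one F6. Asymmetric transfer hydrogenation of F6 (RhCl(Cp*)((R,R)-TsDPEN) or its antipode, whichever consumes the (2R) epimer, HCO2H–Et3N, EtOAc, rt) should reduce the (2R) epimer to the cis alcohol (2R,4R)-5,7-bis(benzyloxy)-2-[4-(benzyloxy)phenyl]-6-{(1R)-1-[4-(benzyloxy)phenyl]ethyl}chroman-4-ol F7 and leave the (2S) ketone. Chromatography then gives flavanone 17, where the route is rejoined at the start of step 11.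

**Further compounds**
F1 | step 8 | 2,4-bis(benzyloxy)-3-{(1R)-1-[4-(benzyloxy)phenyl]ethyl}-6-hydroxybenzaldehyde | C[C@H](c1ccc(OCc2ccccc2)cc1)c1c(OCc2ccccc2)cc(O)c(C=O)c1OCc1ccccc1
F2 | step 8 | lithium [4-(benzyloxy)phenyl]acetylide | [Li]C#Cc1ccc(OCc2ccccc2)cc1
F3 | step 8 | 1-[2,4-bis(benzyloxy)-3-{(1R)-1-[4-(benzyloxy)phenyl]ethyl}-6-hydroxyphenyl]-3-[4-(benzyloxy)phenyl]prop-2-yn-1-ol (carbinol epimers) | C[C@H](c1ccc(OCc2ccccc2)cc1)c1c(OCc2ccccc2)cc(O)c(C(O)C#Cc2ccc(OCc3ccccc3)cc2)c1OCc1ccccc1
F4 | step 5 | racemic 1,3-bis(benzyloxy)-2-{1-[4-(benzyloxy)phenyl]ethyl}-5-(methoxymethoxy)benzene | CC(c1ccc(OCc2ccccc2)cc1)c1c(OCc2ccccc2)cc(OCOC)cc1OCc1ccccc1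
F5 | step 5 | racemic 3,5-bis(benzyloxy)-4-{1-[4-(benzyloxy)phenyl]ethyl}phenol | CC(c1ccc(OCc2ccccc2)cc1)c1c(OCc2ccccc2)cc(O)cc1OCc1ccccc1
F6 | step 9 | 5,7-bis(benzyloxy)-2-[4-(benzyloxy)phenyl]-6-{(1R)-1-[4-(benzyloxy)phenyl]ethyl}chroman-4-one (C2 epimers) | C[C@H](c1ccc(OCc2ccccc2)cc1)c1c(OCc2ccccc2)cc2c(c1OCc1ccccc1)C(=O)CC(c1ccc(OCc3ccccc3)cc1)O2
F7 | step 9 | (2R,4R)-5,7-bis(benzyloxy)-2-[4-(benzyloxy)phenyl]-6-{(1R)-1-[4-(benzyloxy)phenyl]ethyl}chroman-4-ol | C[C@H](c1ccc(OCc2ccccc2)cc1)c1c(OCc2ccccc2)cc2c(c1OCc1ccccc1)[C@H](O)C[C@H](c1ccc(OCc3ccccc3)cc1)O2
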